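Target atoms are numbered as a 1H-indene (C1 ketone, C7 bearing CO2H). The cyclohexene ring (C3a, C4, C5, C6, C7, C7a) is read as the six-membered ring of a bicyclo[3.2.1]octa-2,6-diene: the cis carbon substituents on C7 (carboxyl carbon) and C3a (C3), 1,3-related across C7a, are tied together as a siloxy-alkene bridge. A chiral dirhodium vinylcarbenoid [4+3] (cyclopropanation, then Cope) between a 5,5-diester 2-siloxy-3-hexadecylcyclopentadiene and an ester-terminated vinylcarbene forms C6–C7 and C3a–C4 in one operation, places the C5=C6 alkene and sets C3a, C4 and C7. Ozonolysis of the bridge later frees the acid and a heptadecanoyl ketone, which a β-keto ester grown on C7a closes to the cyclopentenone.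

Key step: step 8

Assumption: the enantiomer of Rh2(PTAD)4 (PTAD = (1-adamantyl)(phthalimido)acetate) used in step 8 is the one selecting the diene face that leads to (1R,4R,5R)-16.

Step 1
Reactants: 1 dibenzyl malonate; 2 (Z)-1,4-dichlorobut-2-ene
Product: 3 dibenzyl cyclopent-3-ene-1,1-dicarboxylate
Conditions: LiH, DMF, 0 °C → rt
Reagents that add atoms: none
Why: Malonic ester double alkylation (substitution, then five-membered ring closure on the cis allylic dichloride); LiH in DMF is chosen because it should favour direct ring closure over the allylically transposed closure to a vinylcyclopropane.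

Step 2
Reactants: 3 dibenzyl cyclopent-3-ene-1,1-dicarboxylate
Product: 4 dibenzyl 4-oxocyclopent-2-ene-1,1-dicarboxylate
Conditions: t-BuOOH (70% aq.), Rh2(cap)4 (cap = caprolactamate, 1 mol %), K2CO3, CH2Cl2, rt
Reagents that add atoms: tert-butyl hydroperoxide, CC(C)(C)OO
Why: Radical allylic oxidation; the symmetric substrate gives one allyl radical, which should be oxygenated at the terminus remote from the quaternary carbon, so the carbonyl ends at C4 and the alkene moves next to C1.

Step 3
Reactants: 4 dibenzyl 4-oxocyclopent-2-ene-1,1-dicarboxylate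
Product: 5 dibenzyl 3-iodo-4-oxocyclopent-2-ene-1,1-dicarboxylate
Conditions: I2, pyridine, CH2Cl2, 0 °C → rt
Reagents that add atoms: iodine, II
Why: α-Iodination of an enone by the pyridine addition/iodination/elimination sequence (Baylis–Hillman-type), a reaction that tolerates a quaternary γ-carbon.

Step 4
Reactants: 5 dibenzyl 3-iodo-4-oxocyclopent-2-ene-1,1-dicarboxylate; 6 hexadec-1-ene
Product: 8 dibenzyl 3-hexadecyl-4-oxocyclopent-2-ene-1,1-dicarboxylate, via B-hexadecyl-9-BBN 7 (not isolated)
Conditions: 6, 9-BBN, THF, 0 °C → rt; then 5, PdCl2(dppf), AsPh3, Cs2CO3, DMF/THF/H2O, rt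
Reagents that add atoms: none
Why: Anti-Markovnikov hydroboration gives the primary alkylborane, and B-alkyl Suzuki–Miyaura coupling with the α-iodoenone places the hexadecyl chain on the enone α-carbon under mild aqueous base that should spare the benzyl esters.

Step 5
Reactants: 8 dibenzyl 3-hexadecyl-4-oxocyclopent-2-ene-1,1-dicarboxylate
Product: 9 dibenzyl 3-[(tert-butyldimethylsilyl)oxy]-4-hexadecylcyclopenta-2,4-diene-1,1-dicarboxylate
Conditions: TBSOTf, Et3N, CH2Cl2, −78 → 0 °C
Reagents that add atoms: tert-butyldimethylsilyl trifluoromethanesulfonate, CC(C)(C)[Si](C)(C)OS(=O)(=O)C(F)(F)F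
Why: Soft enolisation and O-silylation; the only α-hydrogens are at C5, so the cross-conjugated 2-siloxydiene must form, and the quaternary C1 excludes 1,5-hydrogen shifts and makes the two diene faces enantiotopic.

Step 6
Reactants: 10 octadecanal; 11 methyl glyoxylate
Product: 12 methyl (2E)-3-formylnonadec-2-enoate
Conditions: pyrrolidine (20 mol %), PhCO2H (20 mol %), toluene, 4 Å MS, 60 °C
Reagents that add atoms: none
Why: Enamine-mediated crossed aldol condensation of the enolisable aldehyde with the non-enolisable, more electrophilic glyoxylate; dehydration should give the E isomer (formyl trans to the ester), the usual outcome for α-substituted enals.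

Step 7
Reactants: 12 methyl (2E)-3-formylnonadec-2-enoate
Product: 13 methyl (2E)-3-[(E)-({[2-(trifluoromethyl)phenyl]sulfonyl}hydrazinylidene)methyl]nonadec-2-enoate
Conditions: 2-(CF3)C6H4SO2NHNH2, THF, rt
Reagents that add atoms: 2-(trifluoromethyl)benzenesulfonohydrazide, NNS(=O)(=O)c1ccccc1C(F)(F)F
Why: Hydrazone formation is chemoselective for the aldehyde, and the electron-poor sulfonyl group both keeps the NH from adding to the enoate and allows the later diazo release near room temperature (Bamford–Stevens-type).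

Step 8
Reactants: 9 dibenzyl 3-[(tert-butyldimethylsilyl)oxy]-4-hexadecylcyclopenta-2,4-diene-1,1-dicarboxylate; 13 sulfonylhydrazone of methyl (2E)-3-formylnonadec-2-enoate
Product: 16 (1R,4R,5R)-8,8-dibenzyl 4-methyl 7-[(tert-butyldimethylsilyl)oxy]-3,6-dihexadecylbicyclo[3.2.1]octa-2,6-diene-4,8,8-tricarboxylate, via vinyl diazo ester 14 (not isolated), via endo-divinylcyclopropane 15 (not isolated)
Conditions: NaH, CH2Cl2, 0 °C; then 9, Rh2(PTAD)4 (2 mol %) of the required handedness, hexane/CH2Cl2, −20 °C → rt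
Reagents that add atoms: none
Why: Deprotonated 13 loses the sulfinate below room temperature to give diazo ester 14, which the dirhodium catalyst turns into a vinylcarbenoid; its carbenoid carbon adds across the silyl enol ether double bond C2=C3 of 9 in an asynchronous [2+1] closure that begins at C2, the terminus where the siloxy group stabilises the developing positive charge, to give the cis (endo) divinylcyclopropane 15. Compound 15 then undergoes a Cope rearrangement through the obligatory boat transition state, a [3,3] closure that builds the seven-membered ring and, because the one-carbon bridge C(CO2Bn)2 is already in place, the bicyclo[3.2.1]octadiene whose six-membered ring is the cyclohexene of the target; the net new bonds are C1–C2 of 16 (kept from the cyclopropanation) and C4–C5 (made in the Cope step). The closest known reaction type is the rhodium-catalysed tandem cyclopropanation/Cope rearrangement (formal [4+3] cycloaddition) of vinylcarbenoids with cyclopentadienes and 2-siloxydienes, here with the carbene released in situ from an N-sulfonylhydrazone. The bridgeheads C1 and C5 are set together by the face of the flat, achiral diene that the chiral catalyst selects, and C4 by the boat geometry, which places the E-configured ester on the side of the two-carbon bridge, cis to C6. The step needs regiocontrol (secured by the siloxy group, which directs the carbenoid carbon to C2 and not to C5 of the diene), cis-selective cyclopropanation (usual for carbenoids that carry hydrogen and an unsaturated group; a trans isomer could not rearrange at this temperature) and capture of 14 by the catalyst before it cyclises to a pyrazole (slow release at low temperature); the geminal diester stops 1,5-hydrogen shifts in the diene and leaves only the catalyst to distinguish its faces.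

Step 9
Reactants: 16 [4+3] adduct (tricarboxylate)
Product: 18 (1R,4R,5R,8S)-7-[(tert-butyldimethylsilyl)oxy]-3,6-dihexadecyl-4-(methoxycarbonyl)bicyclo[3.2.1]octa-2,6-diene-8-carboxylic acid, via malonic diacid 17 (not isolated)
Conditions: H2 (1 atm), Pd/C, EtOAc/pyridine, rt; filter; pyridine, 80 °C
Reagents that add atoms: none
Why: Hydrogenolysis of the benzyl esters should outpace hydrogenation of the hindered trisubstituted alkene and the tetrasubstituted enol ether, and the geminal diacid then loses CO2 through the usual cyclic transition state in warm pyridine, which also buffers the silyl enol ether; C8 epimers are expected (8S drawn) and both are usable because this centre is equilibrated again in step 11.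

Step 10
Reactants: 18 bicyclic C8 carboxylic acid; 19 potassium methyl malonate
Product: 21 methyl (1R,4R,5R,8S)-7-[(tert-butyldimethylsilyl)oxy]-3,6-dihexadecyl-8-(3-methoxy-3-oxopropanoyl)bicyclo[3.2.1]octa-2,6-diene-4-carboxylate, via acyl imidazolide 20 (not isolated)
Conditions: CDI, THF, rt; then 19, MgCl2, Et3N, MeCN/THF, rt → 40 °C
Reagents that add atoms: none
Why: Acyl imidazolide formation followed by decarboxylative Claisen condensation with the magnesium enolate of the malonate half-ester gives the β-keto ester under near-neutral conditions that should leave the silyl enol ether and the β,γ-unsaturated ester untouched.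

Step 11
Reactants: 21 bicyclic β-keto ester
Product: 23 (3aR,4R,7R,7aS)-3,5-dihexadecyl-2,4-bis(methoxycarbonyl)-1-oxo-3a,4,7,7a-tetrahydro-1H-indene-7-carboxylic acid, via keto acid 22 (not isolated)
Conditions: O3 (1.0 equiv), CH2Cl2, −78 °C; Me2S, −78 °C → rt; then piperidine, AcOH, wet CH2Cl2, rt → 40 °C
Reagents that add atoms: ozone, [O-][O+]=O
Why: Ozone should attack the electron-rich tetrasubstituted silyl enol ether much faster than the trisubstituted ring alkene, releasing the acid on C1 and the heptadecanoyl ketone on C5 of 22; piperidinium acetate then effects an intramolecular Knoevenagel condensation (five-membered aldol closure, dehydration) of the far more acidic β-keto ester methylene onto that ketone, the ring-fusion centre C7a equilibrating through the enamine/enol to the only strain-free, cis-fused cyclopentenone, while C3a, C4 and C7 keep the configuration set in step 8.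

Compound list
1 | dibenzyl malonate | O=C(CC(=O)OCc1ccccc1)OCc1ccccc1 | starting material
2 | (Z)-1,4-dichlorobut-2-ene | ClC/C=C\CCl | starting material
3 | dibenzyl cyclopent-3-ene-1,1-dicarboxylate | O=C(OCc1ccccc1)C2(CC=CC2)C(=O)OCc1ccccc1 | intermediate
4 | dibenzyl 4-oxocyclopent-2-ene-1,1-dicarboxylate | O=C1CC(C=C1)(C(=O)OCc2ccccc2)C(=O)OCc2ccccc2 | intermediate
5 | dibenzyl 3-iodo-4-oxocyclopent-2-ene-1,1-dicarboxylate | O=C1CC(C=C1I)(C(=O)OCc2ccccc2)C(=O)OCc2ccccc2 | intermediate
6 | hexadec-1-ene | CCCCCCCCCCCCCCC=C | starting material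
7 | 9-hexadecyl-9-borabicyclo[3.3.1]nonane | CCCCCCCCCCCCCCCCB1C2CCCC1CCC2 | intermediate (not isolated)
8 | dibenzyl 3-hexadecyl-4-oxocyclopent-2-ene-1,1-dicarboxylate | O=C1CC(C=C1CCCCCCCCCCCCCCCC)(C(=O)OCc2ccccc2)C(=O)OCc2ccccc2 | intermediate
9 | dibenzyl 3-[(tert-butyldimethylsilyl)oxy]-4-hexadecylcyclopenta-2,4-diene-1,1-dicarboxylate | CCCCCCCCCCCCCCCCC1=CC(C=C1O[Si](C)(C)C(C)(C)C)(C(=O)OCc2ccccc2)C(=O)OCc2ccccc2 | intermediate
10 | octadecanal | CCCCCCCCCCCCCCCCCC=O | starting material
11 | methyl glyoxylate | COC(=O)C=O | starting material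
12 | methyl (2E)-3-formylnonadec-2-enoate | CCCCCCCCCCCCCCCC/C(C=O)=C\C(=O)OC | intermediate
13 | methyl (2E)-3-[(E)-({[2-(trifluoromethyl)phenyl]sulfonyl}hydrazinylidene)methyl]nonadec-2-enoate | CCCCCCCCCCCCCCCC/C(=C\C(=O)OC)/C=N/NS(=O)(=O)c1ccccc1C(F)(F)F | intermediate
14 | methyl (2E)-3-(diazomethyl)nonadec-2-enoate | CCCCCCCCCCCCCCCC/C(C=[N+]=[N-])=C\C(=O)OC | intermediate (not isolated)
15 | dibenzyl (1S,5R,6S)-1-[(tert-butyldimethylsilyl)oxy]-2-hexadecyl-6-[(2E)-1-methoxy-1-oxononadec-2-en-3-yl]bicyclo[3.1.0]hex-2-ene-4,4-dicarboxylate (vinyl group endo) | CCCCCCCCCCCCCCCC/C(=C\C(=O)OC)[C@@H]1[C@@H]2C(C(=O)OCc3ccccc3)(C(=O)OCc3ccccc3)C=C(CCCCCCCCCCCCCCCC)[C@]12O[Si](C)(C)C(C)(C)C | intermediate (not isolated)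
16 | (1R,4R,5R)-8,8-dibenzyl 4-methyl 7-[(tert-butyldimethylsilyl)oxy]-3,6-dihexadecylbicyclo[3.2.1]octa-2,6-diene-4,8,8-tricarboxylate | CCCCCCCCCCCCCCCCC1=C[C@H]2C(O[Si](C)(C)C(C)(C)C)=C(CCCCCCCCCCCCCCCC)[C@@H]([C@H]1C(=O)OC)C2(C(=O)OCc1ccccc1)C(=O)OCc1ccccc1 | intermediate
17 | (1R,4R,5R)-7-[(tert-butyldimethylsilyl)oxy]-3,6-dihexadecyl-4-(methoxycarbonyl)bicyclo[3.2.1]octa-2,6-diene-8,8-dicarboxylic acid | CCCCCCCCCCCCCCCCC1=C[C@H]2C(O[Si](C)(C)C(C)(C)C)=C(CCCCCCCCCCCCCCCC)[C@@H]([C@H]1C(=O)OC)C2(C(=O)O)C(=O)O | intermediate (not isolated)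
18 | (1R,4R,5R,8S)-7-[(tert-butyldimethylsilyl)oxy]-3,6-dihexadecyl-4-(methoxycarbonyl)bicyclo[3.2.1]octa-2,6-diene-8-carboxylic acid (8S epimer drawn, carboxyl over the C6=C7 bridge) | CCCCCCCCCCCCCCCCC1=C[C@H]2C(O[Si](C)(C)C(C)(C)C)=C(CCCCCCCCCCCCCCCC)[C@@H]([C@H]1C(=O)OC)[C@@H]2C(=O)O | intermediate
19 | potassium methyl malonate (potassium 3-methoxy-3-oxopropanoate) | COC(=O)CC(=O)[O-].[K+] | starting material
20 | methyl (1R,4R,5R,8S)-7-[(tert-butyldimethylsilyl)oxy]-3,6-dihexadecyl-8-(1H-imidazole-1-carbonyl)bicyclo[3.2.1]octa-2,6-diene-4-carboxylate | CCCCCCCCCCCCCCCCC1=C[C@H]2C(O[Si](C)(C)C(C)(C)C)=C(CCCCCCCCCCCCCCCC)[C@@H]([C@H]1C(=O)OC)[C@@H]2C(=O)n1ccnc1 | intermediate (not isolated)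
21 | methyl (1R,4R,5R,8S)-7-[(tert-butyldimethylsilyl)oxy]-3,6-dihexadecyl-8-(3-methoxy-3-oxopropanoyl)bicyclo[3.2.1]octa-2,6-diene-4-carboxylate | CCCCCCCCCCCCCCCCC1=C[C@H]2C(O[Si](C)(C)C(C)(C)C)=C(CCCCCCCCCCCCCCCC)[C@@H]([C@H]1C(=O)OC)[C@@H]2C(=O)CC(=O)OC | intermediate
22 | (1R,4R,5R,6S)-5-heptadecanoyl-3-hexadecyl-4-(methoxycarbonyl)-6-(3-methoxy-3-oxopropanoyl)cyclohex-2-ene-1-carboxylic acid | CCCCCCCCCCCCCCCCC1=C[C@@H](C(=O)O)[C@@H](C(=O)CC(=O)OC)[C@@H](C(=O)CCCCCCCCCCCCCCCC)[C@H]1C(=O)OC | intermediate (not isolated)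
23 | (3aR,4R,7R,7aS)-3,5-dihexadecyl-2,4-bis(methoxycarbonyl)-1-oxo-3a,4,7,7a-tetrahydro-1H-indene-7-carboxylic acid | CCCCCCCCCCCCCCCCC1=C[C@@H](C(=O)O)[C@H]2C(=O)C(C(=O)OC)=C(CCCCCCCCCCCCCCCC)[C@H]2[C@H]1C(=O)OC | target

Total step count: 11. Longest linear sequence: 9 steps (steps 1–5 and 8–11, from dibenzyl malonate); steps 6 and 7 form the second branch, which joins in step 8.

Steps most likely to fail

Step 8 (key step). The acceptor-free vinyl diazo ester may cyclise to a pyrazole or couple with itself before the catalyst captures it. The siloxy-stabilised zwitterion may close a five-membered ring instead of the cyclopropane. Face selection by the catalyst may be incomplete for a carbene without an α-acceptor. The fallback keeps the same two bonds and the same operation but uses an isolable donor/acceptor diazo compound; it sets out from 9. Heptadecanoyl chloride (commercial) is condensed with 19 (MgCl2, Et3N, MeCN) to methyl 3-oxononadecanoate F1. Tf2O with aqueous Me4NOH should give the E enol triflate methyl (2E)-3-{[(trifluoromethyl)sulfonyl]oxy}nonadec-2-enoate F2. Coupling of F2 with benzyl diazoacetate (Pd(PPh3)4, N-methylmorpholine, DMF, rt) gives 1-benzyl 5-methyl (3E)-2-diazo-3-hexadecylpent-3-enedioate F3. F3 and 9 under Rh2(PTAD)4 of the appropriate hand should give, by the same cyclopropanation/Cope sequence, (1R,4R,5R)-2,8,8-tribenzyl 4-methyl 7-[(tert-butyldimethylsilyl)oxy]-3,6-dihexadecylbicyclo[3.2.1]octa-2,6-diene-2,4,8,8-tetracarboxylate F4, which carries an extra benzyl ester on C2. Hydrogenolysis as in step 9 gives (1R,4R,5R)-7-[(tert-butyldimethylsilyl)oxy]-3,6-dihexadecyl-4-(methoxycarbonyl)bicyclo[3.2.1]octa-2,6-diene-2,8,8-tricarboxylic acid F5. Pyridine at 100 °C should remove one malonic carboxyl and, through the 3-ene tautomer, the vinylogous C2 carboxyl; the ester dienolate formed is protonated at C4, and the route is rejoined at 18. In this variant the C4 configuration rests on that protonation and would have to be checked.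

Step 9. The ring alkene may be reduced during hydrogenolysis, and the silyl enol ether may be lost once the free malonic acid is present. The fallback avoids hydrogen altogether by carrying the diacid as silyl esters; it sets out from 8. Saponification (LiOH, THF/H2O, rt) gives 3-hexadecyl-4-oxocyclopent-2-ene-1,1-dicarboxylic acid F6. TBSOTf (3.3 equiv) and Et3N give bis(tert-butyldimethylsilyl) 3-[(tert-butyldimethylsilyl)oxy]-4-hexadecylcyclopenta-2,4-diene-1,1-dicarboxylate F7. Step 8 conditions with 13 should give (1R,4R,5R)-8,8-bis(tert-butyldimethylsilyl) 4-methyl 7-[(tert-butyldimethylsilyl)oxy]-3,6-dihexadecylbicyclo[3.2.1]octa-2,6-diene-4,8,8-tricarboxylate F8. Methanol at rt cleaves only the silyl esters and returns the route at 17, which is decarboxylated in pyridine as before.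

Step 11. Ozone may over-oxidise the C2=C3 ring alkene, and the centre α to the new ketone may epimerise before ring closure. The fallback is a two-stage cleavage with a titratable oxidant; it sets out from 21. Rubottom oxidation (m-CPBA, 1.0 equiv, NaHCO3, CH2Cl2, −20 °C; then Et3N·3HF) gives methyl (1R,4R,5R,8S)-3,6-dihexadecyl-6-hydroxy-8-(3-methoxy-3-oxopropanoyl)-7-oxobicyclo[3.2.1]oct-2-ene-4-carboxylate F9; its C6 configuration is irrelevant. Periodate cleavage of the α-hydroxy ketone (NaIO4, THF/H2O, rt) gives 22, which is closed with piperidinium acetate as in step 11.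

Further compounds
F1 | step 8 | methyl 3-oxononadecanoate | CCCCCCCCCCCCCCCCC(=O)CC(=O)OC
F2 | step 8 | methyl (2E)-3-{[(trifluoromethyl)sulfonyl]oxy}nonadec-2-enoate | CCCCCCCCCCCCCCCC/C(OS(=O)(=O)C(F)(F)F)=C\C(=O)OC
F3 | step 8 | 1-benzyl 5-methyl (3E)-2-diazo-3-hexadecylpent-3-enedioate | CCCCCCCCCCCCCCCC/C(C(=[N+]=[N-])C(=O)OCc1ccccc1)=C\C(=O)OC
F4 | step 8 | (1R,4R,5R)-2,8,8-tribenzyl 4-methyl 7-[(tert-butyldimethylsilyl)oxy]-3,6-dihexadecylbicyclo[3.2.1]octa-2,6-diene-2,4,8,8-tetracarboxylate | CCCCCCCCCCCCCCCCC1=C(C(=O)OCc3ccccc3)[C@H]2C(O[Si](C)(C)C(C)(C)C)=C(CCCCCCCCCCCCCCCC)[C@@H]([C@H]1C(=O)OC)C2(C(=O)OCc1ccccc1)C(=O)OCc1ccccc1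
F5 | step 8 | (1R,4R,5R)-7-[(tert-butyldimethylsilyl)oxy]-3,6-dihexadecyl-4-(methoxycarbonyl)bicyclo[3.2.1]octa-2,6-diene-2,8,8-tricarboxylic acid | CCCCCCCCCCCCCCCCC1=C(C(=O)O)[C@H]2C(O[Si](C)(C)C(C)(C)C)=C(CCCCCCCCCCCCCCCC)[C@@H]([C@H]1C(=O)OC)C2(C(=O)O)C(=O)O
F6 | step 9 | 3-hexadecyl-4-oxocyclopent-2-ene-1,1-dicarboxylic acid | O=C1CC(C=C1CCCCCCCCCCCCCCCC)(C(=O)O)C(=O)O
F7 | step 9 | bis(tert-butyldimethylsilyl) 3-[(tert-butyldimethylsilyl)oxy]-4-hexadecylcyclopenta-2,4-diene-1,1-dicarboxylate | CCCCCCCCCCCCCCCCC1=CC(C=C1O[Si](C)(C)C(C)(C)C)(C(=O)O[Si](C)(C)C(C)(C)C)C(=O)O[Si](C)(C)C(C)(C)C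
F8 | step 9 | (1R,4R,5R)-8,8-bis(tert-butyldimethylsilyl) 4-methyl 7-[(tert-butyldimethylsilyl)oxy]-3,6-dihexadecylbicyclo[3.2.1]octa-2,6-diene-4,8,8-tricarboxylate | CCCCCCCCCCCCCCCCC1=C[C@H]2C(O[Si](C)(C)C(C)(C)C)=C(CCCCCCCCCCCCCCCC)[C@@H]([C@H]1C(=O)OC)C2(C(=O)O[Si](C)(C)C(C)(C)C)C(=O)O[Si](C)(C)C(C)(C)C
F9 | step 11 | methyl (1R,4R,5R,8S)-3,6-dihexadecyl-6-hydroxy-8-(3-methoxy-3-oxopropanoyl)-7-oxobicyclo[3.2.1]oct-2-ene-4-carboxylate (C6 epimers) | CCCCCCCCCCCCCCCCC1=C[C@H]2C(=O)C(O)(CCCCCCCCCCCCCCCC)[C@@H]([C@H]1C(=O)OC)[C@@H]2C(=O)CC(=O)OC
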